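## Analysis of the target

- The target is an acyclic 1,2-diarylpropan-1-ol of the 8-aryl neolignan type. No ring has to be built; the problem is the three-carbon chain C7–C8–C9 (carbinol carbon, methine, methyl) between two electron-rich benzene rings.
- Ring A is tetrasubstituted: a free hydroxyl, a methoxy group on one ortho carbon, C8 on the other ortho carbon, and an allyl group para to the hydroxyl. Ring B is a 3,4-dimethoxyphenyl group on C7.
- C7 and C8 are the only stereocentres; they are adjacent, both S, and threo. When the C8–ring A and C7–O bonds are eclipsed, the C9 methyl and ring B point to opposite sides, as in an (E)-alkene. The molecule is therefore the formal syn adduct of ring A and OH across an (E)-propenylarene.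
- The C7 hydroxyl is a 3,4-dimethoxybenzylic alcohol with the ring A phenol oxygen five atoms away. Acid ionises C7 and leads to epimerisation or to closure of a 2-aryl-3-methyl-2,3-dihydrobenzofuran.
- The terminal alkene of the allyl group does not survive hydrogenation and migrates into conjugation under strong base or metal hydrides. The guaiacol-type phenol is easily oxidised.
- The difficulty is acyclic control of the C7/C8 diad as one enantiomer, with no ring and no resident stereocentre to help, next to a crowded 1,2,3-trisubstituted junction of ring A at C8.
- The plan rests on one feature: ring B, C7, C8 and C9 together are the carbon skeleton of (E)-methylisoeugenol. Adding ring A to C8 and an oxygen equivalent to C7 on one face of that alkene gives the whole skeleton and both stereocentres in one step.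

## Retrosynthetic reasoning

**C7–O back to C7–B.** The C7–O bond of target 13 is traced back, through borate ester 12, to the C7–B bond of pinacol boronate 11, which is the target with boron in place of the hydroxyl. The cut is made at the heteroatom because the benzylic alcohol is the one group of 13 that tolerates neither acid nor strong heating next to the ring A phenol. A secondary alkylboronic ester cannot ionise and can be carried through hydrogenolysis, carbonate base and a 190 °C rearrangement. The forward oxidation has to move C7 from boron to oxygen with retention and leave the allyl alkene and the phenol alone.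

**Allyl group of ring A.** In 11 the bond between the ring A carbon para to the hydroxyl and the allyl CH2 is cut, and the allyl group is returned to the phenol oxygen in allyl ether 7; dienones 8, 9 and 10 lie between the two. A terminal alkene cannot be present earlier, since it would compete with the propenyl group in the nickel step and would be lost when the benzyl group is removed with hydrogen. Ring A of 7 has both positions ortho to oxygen occupied (methoxy and C8) and only the para position open, so the oxygen already in place decides where the allyl group ends. The forward step has to run two [3,3] shifts without touching the C7–B bond or either stereocentre.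

**Oxygen substituent of ring A.** The O–allyl bond of 7 is cut to phenol 6, and 6 is the debenzylated form of benzyl ether 5. The exchange of benzyl for allyl costs two steps. It lets the ring A oxygen pass through the nickel step with a group that has no alkene and resists alkoxide and low-valent nickel. That group then comes off by hydrogenolysis while the molecule still has no C=C bond.

**The diad.** In 5 two bonds are cut at once, C8–ring A and C7–B. This gives three components:
- (E)-methylisoeugenol 3, which holds ring B, C7, C8 and C9 in the right order and with the geometry that a suprafacial addition converts into the threo pair;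
- aryl bromide 2 as ring A;
- bis(pinacolato)diboron 4.

This cut is preferred to one at C7–C8 or C7–ring B because it alone uses an intact commercial C6–C3 unit and forms the hindered C8–aryl bond and both stereocentres in the same event. The forward reaction has to place the aryl group on C8 and boron on C7 (not the reverse), deliver both to one alkene face, and select the face that gives 5 as the (1S,2R) enantiomer.

**Ring A bromide.** 2 is cut at the O–benzyl bond to commercial 2-bromo-6-methoxyphenol 1, whose bromine already sits ortho to the hydroxyl on the side away from the methoxy group. One O-benzylation gives 2.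

## Alternatives that were turned down

**Alternative 1:** The strategic bond is the one between the ring A carbon para to the phenol oxygen and the allyl CH2.
- Forward key step: the allyl aryl ether A2 already carries the complete (7S,8S) chain, with C7 as its tert-butyldimethylsilyl ether. It is heated to about 190 °C in N,N-diethylaniline. Two consecutive [3,3] shifts move the allyl group from oxygen to the para carbon and give the phenol A1, one desilylation short of the target.
- For: this is a thermal rearrangement of a well-understood type. Its positional outcome is fixed by the two blocked ortho positions, and it needs no reagent and touches no stereocentre. On certainty of the key step it is clearly stronger than the chosen strategy.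
- Against: the step only relays a three-carbon appendage. It builds neither stereocentre nor the hindered C8–ring A bond, so the diad still has to be made in the preparation of A2, and the plan does not say how. The C7 hydroxyl must be silylated and later freed (two steps), because a free benzylic alcohol next to a newly formed phenol would not tolerate 190 °C.
- Comparison: the chosen route keeps this rearrangement as its step 5, on a substrate in which boron does the masking at no cost in steps. It adds what Alternative 1 lacks, a convergent construction of the diad.

**Alternative 2:** A C8–H bond is cut, so C8 becomes stereogenic last, from the 1,1-disubstituted alkene of the 2-aryl allylic alcohol A4, whose carbinol centre is already in place.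
- Forward key step: hydrogenation with [Rh(nbd)(dppb)]BF4 under H2. The cationic rhodium binds hydroxyl and alkene together and delivers hydrogen to the alkene face that the carbinol geometry exposes when allylic strain is minimised. This gives the (1S,2S)-alcohol A3; the aryl bromide stays as the later anchor for the allyl group. The descriptor at C7 changes from R in A4 to S in A3 only because the priorities change.
- For: hydroxyl-directed hydrogenation of 2-substituted allylic alcohols is established, one stereocentre controls the other, and the absolute configuration can come from a routine asymmetric carbonyl reduction or addition. On stereochemical precedent it is stronger than the chosen key step.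
- Against:
  - The alkene carries an aryl group twisted by an ortho silyloxy substituent, so the conformational bias behind the precedent (alkyl or ester at that position) is not assured and the chelate is crowded.
  - A dimethoxybenzylic allylic alcohol is prone to rhodium-mediated 1,3-hydrogen shift to the ketone, which destroys C7, and to C–O hydrogenolysis.
  - The C–Br bond must survive.
  - The sequence is long: A4 must be built with C7 set, and after the key step a cross-coupling for the allyl group and a desilylation remain, roughly twice the length of the chosen route.
- Comparison: the chosen strategy sets both centres and the C8–aryl bond in one step from a commodity alkene and never exposes a free benzylic alcohol to a metal hydride. It pays for this with an unproven enantioselective step.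

**Alternative 3:** Both bonds to C7 are cut (C8–C7 and C7–ring B), so C7 is inserted as a one-carbon unit.
- Forward key step: the chiral (4S,5S)-4,5-dicyclohexyl-1,3,2-dioxaborolane A6, with C8 on boron, is treated with LiCHCl2 at low temperature. With ZnCl2, C8 migrates from boron to carbon with retention and expels one chloride under control of the diol. The Grignard reagent A7 then adds to boron, and ring B migrates with inversion at C7, expelling the second chloride, to give the C7 boronate A5.
- For: two stereospecific 1,2-shifts under reagent control of a C2-symmetric diol are among the most predictable routes to an acyclic boron-bearing stereocentre. The product is the same kind of C7 boronate as in the chosen route and would share the final oxidation. On predictability of the diad it is stronger.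
- Against:
  - C8 must already be stereodefined in A6, which needs its own asymmetric step and a diol exchange.
  - The first migrating group is a secondary benzylic carbon on a 1,2,3-trisubstituted ring, the slow case.
  - After the first shift the chloride-bearing C7 centre can epimerise by chloride exchange.
  - C8 and the diol may be a mismatched pair.
  - The chemistry is cryogenic and stoichiometric in auxiliary, and it is linear, with allyl and silyl ether carried throughout and removed at the end.
- Comparison: the chosen strategy reaches the same type of C7–B compound catalytically from three commercial components in two steps. Alternative 3 would be the natural plan if the nickel chemistry failed altogether.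

Key step: step 2

Assumption: for the unproven enantioselective step, the ligand antipode that delivers the required alkene face cannot be deduced in advance. The steps are written with iPr-BiOX, 4,4'-diisopropyl-4,4',5,5'-tetrahydro-2,2'-bioxazole; the enantiomer that gives 5 is meant, and screening settles the choice.

Remark on descriptors: C8 is R in every boronate (ring A outranks the boron-bearing C7) and S in 12 and 13 (the oxygen-bearing C7 outranks ring A). No bond at C8 changes after step 2.

## Route

Step 1
Reactants: 1 2-bromo-6-methoxyphenol
Product: 2 2-(benzyloxy)-1-bromo-3-methoxybenzene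
Conditions: BnBr, K2CO3, DMF, 25 °C
Reagents that add atoms: benzyl bromide, BrCc1ccccc1
Why: Williamson etherification of the phenoxide with a benzylic bromide; the aryl C–Br bond is untouched.

Step 2
Reactants: 2 2-(benzyloxy)-1-bromo-3-methoxybenzene; 3 (E)-methylisoeugenol, 1,2-dimethoxy-4-[(1E)-prop-1-en-1-yl]benzene; 4 bis(pinacolato)diboron
Product: 5 2-[(1S,2R)-2-[2-(benzyloxy)-3-methoxyphenyl]-1-(3,4-dimethoxyphenyl)propyl]-4,4,5,5-tetramethyl-1,3,2-dioxaborolane
Conditions: NiCl2·DME (10 mol %), iPr-BiOX (12 mol %, whichever enantiomer gives 5), KOMe, DMA, 30 °C
Reagents that add atoms: none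
Why: Proposed new method: zerovalent nickel formed from NiCl2·DME, KOMe and 4 should insert into the C–Br bond of 2, and the arylnickel species should add across the alkene of 3 with ring A going to C8 and nickel to C7, where the electron-rich ring B holds it as an η3-benzyl; methoxide-activated 4 then transfers a boryl group to nickel, and C7–B reductive elimination with retention releases 5. The closest known reaction type is the racemic, syn-selective nickel-catalysed 1,2-arylboration of alkenylarenes with aryl bromides and B2pin2 that places boron on the benzylic carbon; the new element is control of the alkene face by a chiral bis(oxazoline) on nickel. No ring is closed. C8 is set in the migratory insertion, whose enantiotopic face is chosen by the ligand, and C7 follows from it because insertion and reductive elimination are both suprafacial, so the (E) geometry of 3 becomes the threo (1S,2R) pair. Regiochemistry is secured by benzylic stabilisation of nickel at C7 by ring B; chemoselectivity by the absence of any second alkene, which is why the ring A oxygen carries benzyl and not allyl; diastereoselectivity by the geometric purity of 3, provided C–B bond formation outruns epimerisation of the benzylnickel. The ligand must bind nickel firmly enough to suppress the ligand-free racemic pathway.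

Step 3
Reactants: 5 2-[(1S,2R)-2-[2-(benzyloxy)-3-methoxyphenyl]-1-(3,4-dimethoxyphenyl)propyl]-4,4,5,5-tetramethyl-1,3,2-dioxaborolane
Product: 6 2-[(1S,2R)-1-(3,4-dimethoxyphenyl)-1-(4,4,5,5-tetramethyl-1,3,2-dioxaborolan-2-yl)propan-2-yl]-6-methoxyphenol
Conditions: H2 (1 atm), 10% Pd/C, EtOAc, 25 °C
Reagents that add atoms: none
Why: Hydrogenolysis of the aryl benzyl ether over Pd/C; the alkyl C–B bond, the methyl ethers and both stereocentres are inert to these conditions, and the step is run while the molecule has no C=C bond. Reversible binding of the freed phenol oxygen to the neighbouring boron is possible and is taken into account in step 4.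

Step 4
Reactants: 6 2-[(1S,2R)-1-(3,4-dimethoxyphenyl)-1-(4,4,5,5-tetramethyl-1,3,2-dioxaborolan-2-yl)propan-2-yl]-6-methoxyphenol
Product: 7 2-[(1S,2R)-1-(3,4-dimethoxyphenyl)-2-[3-methoxy-2-(prop-2-en-1-yloxy)phenyl]propyl]-4,4,5,5-tetramethyl-1,3,2-dioxaborolane
Conditions: allyl bromide, K2CO3, acetone, 56 °C
Reagents that add atoms: allyl bromide, C=CCBr
Why: Williamson O-alkylation of the phenoxide with a reactive allylic bromide under carbonate base, which a secondary alkyl pinacol boronate tolerates; both ortho positions are blocked against C-allylation.

Step 5
Reactants: 7 2-[(1S,2R)-1-(3,4-dimethoxyphenyl)-2-[3-methoxy-2-(prop-2-en-1-yloxy)phenyl]propyl]-4,4,5,5-tetramethyl-1,3,2-dioxaborolane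
Product: 11 2-[(1S,2R)-1-(3,4-dimethoxyphenyl)-1-(4,4,5,5-tetramethyl-1,3,2-dioxaborolan-2-yl)propan-2-yl]-6-methoxy-4-(prop-2-en-1-yl)phenol, via methoxy-side ortho-dienone 8 (not isolated), via chain-side ortho-dienone 9 (not isolated), via para-dienone 10 (not isolated)
Conditions: PhNEt2, 190 °C, sealed tube (Ar)
Reagents that add atoms: none
Why: Aromatic para-Claisen rearrangement: a [3,3] shift takes the allyl group from oxygen to either ortho carbon (dienones 8 and 9, formed in parallel), neither of which can enolise because both carry a substituent, so a Cope [3,3] shift moves it on to the para carbon (10) and tautomerisation gives phenol 11. The two allylic transpositions cancel, so the group arrives as CH2–CH=CH2, and C7, C8 and the C–B bond lie outside the pericyclic arrays and should be unchanged.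

Step 6
Reactants: 11 2-[(1S,2R)-1-(3,4-dimethoxyphenyl)-1-(4,4,5,5-tetramethyl-1,3,2-dioxaborolan-2-yl)propan-2-yl]-6-methoxy-4-(prop-2-en-1-yl)phenol
Product: 13 2-[(1S,2S)-1-(3,4-dimethoxyphenyl)-1-hydroxypropan-2-yl]-6-methoxy-4-(prop-2-en-1-yl)phenol, via C7 borate ester 12 (not isolated)
Conditions: NaBO3·4H2O, THF/H2O (1:1), 25 °C; pH 7 phosphate work-up
Reagents that add atoms: sodium perborate tetrahydrate, [Na+].[O-]OB=O.O.O.O.O
Why: Oxidation of a secondary alkylboronic ester: the peroxoborate oxygen adds to boron and C7 migrates from boron to oxygen with retention to give 12, which is hydrolysed in the same flask to 13. The oxidant is nucleophilic and should not epoxidise the isolated alkene, and a neutral work-up with deactivated silica avoids ionisation of the new benzylic alcohol.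

## Compound list

1 | 2-bromo-6-methoxyphenol | COc1cccc(Br)c1O | starting material
2 | 2-(benzyloxy)-1-bromo-3-methoxybenzene | COc1cccc(Br)c1OCc1ccccc1 | intermediate
3 | (E)-methylisoeugenol, 1,2-dimethoxy-4-[(1E)-prop-1-en-1-yl]benzene | C/C=C/c1ccc(OC)c(OC)c1 | starting material
4 | bis(pinacolato)diboron | CC1(C)OB(OC1(C)C)B1OC(C)(C)C(C)(C)O1 | starting material
5 | 2-[(1S,2R)-2-[2-(benzyloxy)-3-methoxyphenyl]-1-(3,4-dimethoxyphenyl)propyl]-4,4,5,5-tetramethyl-1,3,2-dioxaborolane | COc1cccc([C@H](C)[C@H](B2OC(C)(C)C(C)(C)O2)c2ccc(OC)c(OC)c2)c1OCc1ccccc1 | intermediate
6 | 2-[(1S,2R)-1-(3,4-dimethoxyphenyl)-1-(4,4,5,5-tetramethyl-1,3,2-dioxaborolan-2-yl)propan-2-yl]-6-methoxyphenol | COc1cccc([C@H](C)[C@H](B2OC(C)(C)C(C)(C)O2)c2ccc(OC)c(OC)c2)c1O | intermediate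
7 | 2-[(1S,2R)-1-(3,4-dimethoxyphenyl)-2-[3-methoxy-2-(prop-2-en-1-yloxy)phenyl]propyl]-4,4,5,5-tetramethyl-1,3,2-dioxaborolane | COc1cccc([C@H](C)[C@H](B2OC(C)(C)C(C)(C)O2)c2ccc(OC)c(OC)c2)c1OCC=C | intermediate
8 | 2-[(1S,2R)-1-(3,4-dimethoxyphenyl)-1-(4,4,5,5-tetramethyl-1,3,2-dioxaborolan-2-yl)propan-2-yl]-6-methoxy-6-(prop-2-en-1-yl)cyclohexa-2,4-dien-1-one, both epimers at ring C6 | C=CCC1(OC)C=CC=C([C@H](C)[C@H](B2OC(C)(C)C(C)(C)O2)c2ccc(OC)c(OC)c2)C1=O | intermediate
9 | 6-[(1S,2R)-1-(3,4-dimethoxyphenyl)-1-(4,4,5,5-tetramethyl-1,3,2-dioxaborolan-2-yl)propan-2-yl]-2-methoxy-6-(prop-2-en-1-yl)cyclohexa-2,4-dien-1-one, both epimers at ring C6 | C=CCC1([C@H](C)[C@H](B2OC(C)(C)C(C)(C)O2)c2ccc(OC)c(OC)c2)C=CC=C(OC)C1=O | intermediate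
10 | 2-[(1S,2R)-1-(3,4-dimethoxyphenyl)-1-(4,4,5,5-tetramethyl-1,3,2-dioxaborolan-2-yl)propan-2-yl]-6-methoxy-4-(prop-2-en-1-yl)cyclohexa-2,5-dien-1-one, both epimers at ring C4 | C=CCC1C=C(OC)C(=O)C([C@H](C)[C@H](B2OC(C)(C)C(C)(C)O2)c2ccc(OC)c(OC)c2)=C1 | intermediate
11 | 2-[(1S,2R)-1-(3,4-dimethoxyphenyl)-1-(4,4,5,5-tetramethyl-1,3,2-dioxaborolan-2-yl)propan-2-yl]-6-methoxy-4-(prop-2-en-1-yl)phenol | C=CCc1cc(OC)c(O)c([C@H](C)[C@H](B2OC(C)(C)C(C)(C)O2)c2ccc(OC)c(OC)c2)c1 | intermediate
12 | 2-[(1S,2S)-1-(3,4-dimethoxyphenyl)-1-[(4,4,5,5-tetramethyl-1,3,2-dioxaborolan-2-yl)oxy]propan-2-yl]-6-methoxy-4-(prop-2-en-1-yl)phenol | C=CCc1cc(OC)c(O)c([C@H](C)[C@H](OB2OC(C)(C)C(C)(C)O2)c2ccc(OC)c(OC)c2)c1 | intermediate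
13 | 2-[(1S,2S)-1-(3,4-dimethoxyphenyl)-1-hydroxypropan-2-yl]-6-methoxy-4-(prop-2-en-1-yl)phenol | C=CCc1cc(OC)c(O)c([C@H](C)[C@H](O)c2ccc(OC)c(OC)c2)c1 | target

## Step count and least certain steps

Total step count: 6. Longest linear sequence: 6 steps (1 → 2 → 5 → 6 → 7 → 11 → 13); 3 and 4 enter at step 2 as purchased.

**Step 2 (key step, proposed new method).**
- Most likely failure: insufficient enantiofacial discrimination. Nickel not bound to the chiral ligand (solvated by DMA) can run the racemic pathway in the background, and the ligand must share the metal with an ortho-benzyloxy aryl group during insertion.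
- Further possible failures:
  - reversal of regiochemistry if a borylnickel species adds to the alkene before the aryl group is transferred;
  - erosion of the syn relationship if the benzylnickel at C7 epimerises before C–B bond formation;
  - direct borylation or reduction of the hindered aryl bromide.
- Fallback (known chemistry, classical resolution in place of catalyst control), setting out from 2, 3 and 4 and returning at 6:
  - The three components are combined under the established ligand-free racemic protocol (NiCl2·DME, KOMe, DMA). This should give 5 together with its enantiomer, the (1R,2S)-benzyl ether boronate F1.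
  - The racemate is hydrogenolysed as in step 3 to 6 and its enantiomer, the (1R,2S)-phenol boronate F2.
  - The mixture is acylated with (1S)-(−)-camphanic chloride (Et3N, DMAP, CH2Cl2) to the (1S)-camphanate ester of the (1S,2R)-phenol F3 and the (1S)-camphanate ester of the (1R,2S)-phenol F4.
  - The diastereomers are separated by crystallisation or chromatography on silica.
  - Methanolysis of F3 (K2CO3, MeOH, 0 °C) returns 6 as a single enantiomer, and the route continues at step 4.

**Step 5.**
- Most likely failure: degradation at 190 °C. The phenol liberated next to boron may cleave the benzylic C–B bond by protonation, and the allyl group may be lost from oxygen if the relay from the ortho-dienones to the para position is slow.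
- Fallback (cross-coupling in place of the sigmatropic relay), setting out from 6, bypassing steps 4 and 5, and returning at 11:
  - Phenol 6 is brominated para to the hydroxyl with N-bromosuccinimide (MeCN, 0 °C) to the 4-bromophenol boronate F5.
  - The allyl group is introduced by Stille coupling with allyltributylstannane (Pd(PPh3)4, DMF, 80 °C), which gives 11 directly. The secondary alkyl pinacol boronate should not transmetalate under these conditions.

**Step 4.**
- Most likely failure: sluggish alkylation with competing base-induced loss of boron. The phenoxide is flanked by two ortho substituents and can bind the neighbouring boron as an internal ate complex.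
- Fallback, setting out from 6 and returning at 7 with no new intermediate: Mitsunobu etherification of 6 with allyl alcohol (PPh3, diisopropyl azodicarboxylate, THF, 0 to 25 °C). It forms the same O–allyl bond without carbonate base or a metal phenoxide.

## Further compounds

F1 | step 2 | 2-[(1R,2S)-2-[2-(benzyloxy)-3-methoxyphenyl]-1-(3,4-dimethoxyphenyl)propyl]-4,4,5,5-tetramethyl-1,3,2-dioxaborolane (enantiomer of 5) | COc1cccc([C@@H](C)[C@@H](B2OC(C)(C)C(C)(C)O2)c2ccc(OC)c(OC)c2)c1OCc1ccccc1
F2 | step 2 | 2-[(1R,2S)-1-(3,4-dimethoxyphenyl)-1-(4,4,5,5-tetramethyl-1,3,2-dioxaborolan-2-yl)propan-2-yl]-6-methoxyphenol (enantiomer of 6) | COc1cccc([C@@H](C)[C@@H](B2OC(C)(C)C(C)(C)O2)c2ccc(OC)c(OC)c2)c1O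
F3 | step 2 | 2-[(1S,2R)-1-(3,4-dimethoxyphenyl)-1-(4,4,5,5-tetramethyl-1,3,2-dioxaborolan-2-yl)propan-2-yl]-6-methoxyphenyl (1S,4R)-4,7,7-trimethyl-3-oxo-2-oxabicyclo[2.2.1]heptane-1-carboxylate | C[C@@]12CC[C@@](C1(C)C)(OC2=O)C(=O)Oc1c(OC)cccc1[C@H](C)[C@H](B3OC(C)(C)C(C)(C)O3)c1ccc(OC)c(OC)c1
F4 | step 2 | 2-[(1R,2S)-1-(3,4-dimethoxyphenyl)-1-(4,4,5,5-tetramethyl-1,3,2-dioxaborolan-2-yl)propan-2-yl]-6-methoxyphenyl (1S,4R)-4,7,7-trimethyl-3-oxo-2-oxabicyclo[2.2.1]heptane-1-carboxylate | C[C@@]12CC[C@@](C1(C)C)(OC2=O)C(=O)Oc1c(OC)cccc1[C@@H](C)[C@@H](B3OC(C)(C)C(C)(C)O3)c1ccc(OC)c(OC)c1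
F5 | step 5 | 4-bromo-2-[(1S,2R)-1-(3,4-dimethoxyphenyl)-1-(4,4,5,5-tetramethyl-1,3,2-dioxaborolan-2-yl)propan-2-yl]-6-methoxyphenol | Brc1cc(OC)c(O)c([C@H](C)[C@H](B2OC(C)(C)C(C)(C)O2)c2ccc(OC)c(OC)c2)c1
F0 | step 4 | none | none
A1 | alternative 1 | 2-[(1S,2S)-1-(tert-butyldimethylsilyloxy)-1-(3,4-dimethoxyphenyl)propan-2-yl]-6-methoxy-4-(prop-2-en-1-yl)phenol | C=CCc1cc(OC)c(O)c([C@H](C)[C@H](O[Si](C)(C)C(C)(C)C)c2ccc(OC)c(OC)c2)c1
A2 | alternative 1 | tert-butyl{(1S,2S)-1-(3,4-dimethoxyphenyl)-2-[3-methoxy-2-(prop-2-en-1-yloxy)phenyl]propoxy}dimethylsilane | COc1cccc([C@H](C)[C@H](O[Si](C)(C)C(C)(C)C)c2ccc(OC)c(OC)c2)c1OCC=C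
A3 | alternative 2 | (1S,2S)-2-[5-bromo-2-(tert-butyldimethylsilyloxy)-3-methoxyphenyl]-1-(3,4-dimethoxyphenyl)propan-1-ol | Brc1cc(OC)c(O[Si](C)(C)C(C)(C)C)c([C@H](C)[C@H](O)c2ccc(OC)c(OC)c2)c1
A4 | alternative 2 | (1R)-2-[5-bromo-2-(tert-butyldimethylsilyloxy)-3-methoxyphenyl]-1-(3,4-dimethoxyphenyl)prop-2-en-1-ol | Brc1cc(OC)c(O[Si](C)(C)C(C)(C)C)c(C(=C)[C@H](O)c2ccc(OC)c(OC)c2)c1
A5 | alternative 3 | (4S,5S)-2-[(1S,2R)-2-[2-(tert-butyldimethylsilyloxy)-3-methoxy-5-(prop-2-en-1-yl)phenyl]-1-(3,4-dimethoxyphenyl)propyl]-4,5-dicyclohexyl-1,3,2-dioxaborolane | C=CCc1cc(OC)c(O[Si](C)(C)C(C)(C)C)c([C@H](C)[C@H](B2O[C@@H](C3CCCCC3)[C@H](C3CCCCC3)O2)c2ccc(OC)c(OC)c2)c1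
A6 | alternative 3 | (4S,5S)-2-[(1S)-1-[2-(tert-butyldimethylsilyloxy)-3-methoxy-5-(prop-2-en-1-yl)phenyl]ethyl]-4,5-dicyclohexyl-1,3,2-dioxaborolane | C=CCc1cc(OC)c(O[Si](C)(C)C(C)(C)C)c([C@H](C)B2O[C@@H](C3CCCCC3)[C@H](C3CCCCC3)O2)c1
A7 | alternative 3 | 3,4-dimethoxyphenylmagnesium bromide | COc1ccc([Mg]Br)cc1OC
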